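**Retrosynthetic overview**

1. The chain is numbered C1 (OCH2) to C9 (CH2 on the ring) and the ring carbons C1'–C6'. The oleate C–O bond at C1 is made last, from allylic alcohol 21 and oleic acid 22, after desilylation of 20.
2. The strategy rests on the C6=C7 olefin: E, trisubstituted, CH3 on C7, lying between the C4–C5 and C8–C9 ethylene spacers. It is the imprint of a terminal alkyne that took up CH3 at C7 and C5 at C6 on the same side. It is cut at C7–CH3 and C5–C6 into ring alkyne 7, Me3Al 11 and homoallylic bromide 17.
3. Alkyne 7 comes from (S)-α-ionone 1 by conjugate reduction and enol phosphate elimination. The only stereocentre, C1' (S), is bought and never touched.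
4. Bromide 17 comes from but-3-yn-1-ol 8: the same methylalumination sets its C2=C3 E-olefin, followed by formaldehyde trapping, protecting-group exchange and bromination.
5. No ring is formed anywhere; the cyclohexene C1'–C6' is carried intact from 1.

Key step: step 8

Assumption: (S)-α-ionone 1 is taken as a purchasable enantioenriched material (otherwise resolved from the cheap racemate); its enantiomeric purity is carried into 23 unchanged.

**Route**

Step 1
Reactants: 1 (S)-α-ionone
Product: 3 (S)-dihydro-α-ionone [4-((1S)-2,6,6-trimethylcyclohex-2-en-1-yl)butan-2-one], via silyl enol ether 2 (not isolated)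
Conditions: [(Ph3P)CuH]6 (2 mol%), PhMe2SiH (1.3 equiv), toluene, rt; then 1 M aq. HCl, THF, 0 °C
Reagents that add atoms: none
Why: Catalytic copper hydride conjugate reduction delivers hydride to the β-carbon of the E-enone and holds the product as silyl enol ether 2, so the ketone is not over-reduced, the isolated trisubstituted ring alkene is not a substrate, and the base-free medium leaves the γ-stereocentre (S) as bought.

Step 2
Reactants: 3 (S)-dihydro-α-ionone
Product: 7 (6S)-6-(but-3-yn-1-yl)-1,5,5-trimethylcyclohex-1-ene, via lithium enolate 4 (not isolated), via enol phosphate 5 (not isolated), via lithium acetylide 6 (not isolated)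
Conditions: LiN(i-Pr)2 (1.05 equiv), THF, −78 °C; ClP(O)(OEt)2 (1.1 equiv), −78 °C → rt; added to LiN(i-Pr)2 (2.3 equiv), THF, −78 °C → rt; then H2O
Reagents that add atoms: none
Why: This is the methyl ketone to terminal alkyne conversion through the enol phosphate (kinetic deprotonation on the CH3 side, O-phosphorylation, base-induced elimination to the acetylide); nothing else in 3 is acidic enough for the amide base, so the ring alkene and the stereocentre persist.

Step 3
Reactants: 8 but-3-yn-1-ol
Product: 10 1-[(but-3-yn-1-yloxy)methyl]-4-methoxybenzene, via sodium alkoxide 9 (not isolated)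
Conditions: NaH (1.05 equiv), THF/DMF, 0 °C; 4-methoxybenzyl chloride, Bu4NI (cat.), 0 °C → rt
Reagents that add atoms: 4-methoxybenzyl chloride, COc1ccc(CCl)cc1
Why: Williamson ether synthesis; one equivalent of NaH removes the hydroxyl proton, far more acidic than the alkyne C–H, and the alkoxide displaces the benzylic chloride under iodide catalysis.

Step 4
Reactants: 10 1-[(but-3-yn-1-yloxy)methyl]-4-methoxybenzene; 11 trimethylaluminium
Product: 14 (2E)-5-[(4-methoxybenzyl)oxy]-3-methylpent-2-en-1-ol, via alkenylalane 12 (not isolated), via lithium alanate 13 (not isolated)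
Conditions: Me3Al (2.5 equiv), Cp2ZrCl2 (25 mol%), CH2Cl2, 0 °C → rt; volatiles removed in vacuo; hexane/THF, n-BuLi (1.05 equiv), −78 → 0 °C; (CH2O)n (3 equiv), rt; aq. potassium sodium tartrate
Reagents that add atoms: trimethylaluminium (compound 11), C[Al](C)C; paraformaldehyde (as formaldehyde), C=O
Why: Zirconium-catalysed syn-methylalumination (Negishi carboalumination) places CH3 on the internal and aluminium on the terminal alkyne carbon, and the alkenyl group of the derived alanate adds to formaldehyde with retention, which fixes the E geometry; the benzylic ether only coordinates aluminium.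

Step 5
Reactants: 14 (2E)-5-[(4-methoxybenzyl)oxy]-3-methylpent-2-en-1-ol
Product: 15 tert-butyl({(2E)-5-[(4-methoxybenzyl)oxy]-3-methylpent-2-en-1-yl}oxy)dimethylsilane
Conditions: TBSCl (1.2 equiv), imidazole (2 equiv), CH2Cl2, 0 °C → rt
Reagents that add atoms: tert-butyldimethylsilyl chloride, CC(C)(C)[Si](C)(C)Cl
Why: Standard imidazole-mediated silylation of a primary allylic alcohol.

Step 6
Reactants: 15 tert-butyl({(2E)-5-[(4-methoxybenzyl)oxy]-3-methylpent-2-en-1-yl}oxy)dimethylsilane
Product: 16 (3E)-5-[(tert-butyldimethylsilyl)oxy]-3-methylpent-3-en-1-ol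
Conditions: DDQ (1.3 equiv), CH2Cl2/aq. NaH2PO4–Na2HPO4 buffer (pH 7), 0 °C → rt
Reagents that add atoms: none
Why: Oxidative cleavage of the electron-rich 4-methoxybenzyl ether by DDQ (benzylic hydride abstraction, then hydrolysis of the oxocarbenium ion) under buffered conditions that leave the silyl ether and the trisubstituted alkene alone.

Step 7
Reactants: 16 (3E)-5-[(tert-butyldimethylsilyl)oxy]-3-methylpent-3-en-1-ol
Product: 17 {[(2E)-5-bromo-3-methylpent-2-en-1-yl]oxy}(tert-butyl)dimethylsilane
Conditions: CBr4 (1.3 equiv), PPh3 (1.4 equiv), 2,6-lutidine (0.3 equiv), CH2Cl2, 0 °C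
Reagents that add atoms: carbon tetrabromide, BrC(Br)(Br)Br
Why: Appel bromination; bromide displaces the alkoxyphosphonium ion in an SN2 step at the unhindered primary carbon, and lutidine buffers HBr so the allylic silyl ether survives.

Step 8
Reactants: 7 (6S)-6-(but-3-yn-1-yl)-1,5,5-trimethylcyclohex-1-ene; 11 trimethylaluminium; 17 {[(2E)-5-bromo-3-methylpent-2-en-1-yl]oxy}(tert-butyl)dimethylsilane
Product: 20 tert-butyldimethylsilyl ether of (2E,6E)-3,7-dimethyl-9-[(1S)-2,6,6-trimethylcyclohex-2-en-1-yl]nona-2,6-dien-1-ol, via alkenylalane 18 (not isolated), via alkenylzinc chloride 19 (not isolated)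
Conditions: 7 (1.3 equiv), Me3Al (2.6 equiv), Cp2ZrCl2 (20 mol%), CH2Cl2, rt; volatiles and excess Me3Al removed in vacuo; THF, ZnCl2 (1.3 equiv), 0 °C → rt; then 17 (1.0 equiv), Pd2(dba)3 (2 mol%), P(c-C5H9)3 (8 mol%), N-methylimidazole (2 equiv), THF/NMP, 80 °C
Reagents that add atoms: trimethylaluminium (compound 11), C[Al](C)C
Why: Cp2ZrCl2 (tetravalent zirconium) and Me3Al form a bimetallic methylzirconium species that adds CH3 and metal syn across the terminal alkyne of 7, CH3 to the internal carbon C7 and aluminium to C6 (18); ZnCl2 then moves the alkenyl group to zinc with retention (19), and zerovalent palladium carrying the bulky, electron-rich P(c-C5H9)3 adds oxidatively to the primary C5–Br bond of 17 in an SN2-like step, transmetalates with 19 and eliminates reductively to form C5–C6 faster than β-hydride loss. Both halves are known reaction types, namely zirconium-catalysed methylalumination of terminal alkynes with zinc-assisted palladium coupling of the alkenylmetal, and the palladium/trialkylphosphine Negishi coupling of alkenylzinc halides with unactivated primary alkyl bromides; the step asks that they run in sequence in one flask. No ring is closed and no stereocentre is created, and the (S) centre at C1' lies three bonds from the nearest metal-bearing carbon and is not touched. The step needs regio- and syn-selective carbometalation, which together fix the E geometry of C6=C7 and are secured by the terminal, propargylically unbranched alkyne, and it needs alkenyl rather than methyl transfer in the coupling, helped by stripping excess Me3Al before ZnCl2 is added. The trisubstituted ring alkene is inert to carbometalation, and the allylic oxygen is carried as a silyl ether because an allylic ester would ionise at zerovalent palladium.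

Step 9
Reactants: 20 tert-butyldimethylsilyl ether of (2E,6E)-3,7-dimethyl-9-[(1S)-2,6,6-trimethylcyclohex-2-en-1-yl]nona-2,6-dien-1-ol
Product: 21 (2E,6E)-3,7-dimethyl-9-[(1S)-2,6,6-trimethylcyclohex-2-en-1-yl]nona-2,6-dien-1-ol
Conditions: Bu4NF (1.2 equiv), THF, 0 °C → rt
Reagents that add atoms: none
Why: Fluoride-driven Si–O cleavage; none of the three trisubstituted alkenes is affected.

Step 10
Reactants: 21 (2E,6E)-3,7-dimethyl-9-[(1S)-2,6,6-trimethylcyclohex-2-en-1-yl]nona-2,6-dien-1-ol; 22 oleic acid
Product: 23 (2E,6E)-3,7-dimethyl-9-[(1S)-2,6,6-trimethylcyclohex-2-en-1-yl]nona-2,6-dien-1-yl (9Z)-octadec-9-enoate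
Conditions: DCC (1.2 equiv), DMAP (10 mol%), CH2Cl2, 0 °C → rt
Reagents that add atoms: none
Why: Steglich esterification; the O-acylisourea from DCC is relayed through the acylpyridinium of DMAP to the primary allylic alcohol under neutral conditions, so neither the ionisable allylic C–O bond nor the Z-olefin of the oleoyl chain is disturbed.

**Compound list**

1 | (S)-α-ionone, (3E)-4-[(1S)-2,6,6-trimethylcyclohex-2-en-1-yl]but-3-en-2-one | CC(=O)/C=C/[C@@H]1C(C)=CCCC1(C)C | starting material
2 | dimethyl(phenyl)silyl enol ether of 3 (enol geometry not defined) | CC(O[Si](C)(C)c1ccccc1)=CC[C@@H]1C(C)=CCCC1(C)C | intermediate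
3 | (S)-dihydro-α-ionone, 4-[(1S)-2,6,6-trimethylcyclohex-2-en-1-yl]butan-2-one | CC(=O)CC[C@@H]1C(C)=CCCC1(C)C | intermediate
4 | lithium 4-[(1S)-2,6,6-trimethylcyclohex-2-en-1-yl]but-1-en-2-olate | [Li+].[O-]C(=C)CC[C@@H]1C(C)=CCCC1(C)C | intermediate
5 | diethyl 4-[(1S)-2,6,6-trimethylcyclohex-2-en-1-yl]but-1-en-2-yl phosphate | C=C(OP(=O)(OCC)OCC)CC[C@@H]1C(C)=CCCC1(C)C | intermediate
6 | lithium acetylide of 7 | [Li]C#CCC[C@@H]1C(C)=CCCC1(C)C | intermediate
7 | (6S)-6-(but-3-yn-1-yl)-1,5,5-trimethylcyclohex-1-ene | C#CCC[C@@H]1C(C)=CCCC1(C)C | intermediate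
8 | but-3-yn-1-ol | C#CCCO | starting material
9 | sodium but-3-yn-1-olate | [Na+].[O-]CCC#C | intermediate
10 | 1-[(but-3-yn-1-yloxy)methyl]-4-methoxybenzene | C#CCCOCc1ccc(OC)cc1 | intermediate
11 | trimethylaluminium | C[Al](C)C | starting material
12 | {(1E)-4-[(4-methoxybenzyl)oxy]-2-methylbut-1-en-1-yl}dimethylalane | C[Al](C)/C=C(\C)CCOCc1ccc(OC)cc1 | intermediate
13 | lithium butyl{(1E)-4-[(4-methoxybenzyl)oxy]-2-methylbut-1-en-1-yl}dimethylalanate | [Li+].CCCC[Al-](C)(C)/C=C(\C)CCOCc1ccc(OC)cc1 | intermediate
14 | (2E)-5-[(4-methoxybenzyl)oxy]-3-methylpent-2-en-1-ol | OC/C=C(\C)CCOCc1ccc(OC)cc1 | intermediate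
15 | tert-butyl({(2E)-5-[(4-methoxybenzyl)oxy]-3-methylpent-2-en-1-yl}oxy)dimethylsilane | CC(C)(C)[Si](C)(C)OC/C=C(\C)CCOCc1ccc(OC)cc1 | intermediate
16 | (3E)-5-[(tert-butyldimethylsilyl)oxy]-3-methylpent-3-en-1-ol | CC(C)(C)[Si](C)(C)OC/C=C(\C)CCO | intermediate
17 | {[(2E)-5-bromo-3-methylpent-2-en-1-yl]oxy}(tert-butyl)dimethylsilane | CC(C)(C)[Si](C)(C)OC/C=C(\C)CCBr | intermediate
18 | dimethyl{(1E)-2-methyl-4-[(1S)-2,6,6-trimethylcyclohex-2-en-1-yl]but-1-en-1-yl}alane | C[Al](C)/C=C(\C)CC[C@@H]1C(C)=CCCC1(C)C | intermediate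
19 | chloro{(1E)-2-methyl-4-[(1S)-2,6,6-trimethylcyclohex-2-en-1-yl]but-1-en-1-yl}zinc | Cl[Zn]/C=C(\C)CC[C@@H]1C(C)=CCCC1(C)C | intermediate
20 | tert-butyldimethylsilyl ether of (2E,6E)-3,7-dimethyl-9-[(1S)-2,6,6-trimethylcyclohex-2-en-1-yl]nona-2,6-dien-1-ol | CC(C)(C)[Si](C)(C)OC/C=C(\C)CC/C=C(\C)CC[C@@H]1C(C)=CCCC1(C)C | intermediate
21 | (2E,6E)-3,7-dimethyl-9-[(1S)-2,6,6-trimethylcyclohex-2-en-1-yl]nona-2,6-dien-1-ol | OC/C=C(\C)CC/C=C(\C)CC[C@@H]1C(C)=CCCC1(C)C | intermediate
22 | oleic acid, (9Z)-octadec-9-enoic acid | CCCCCCCC/C=C\CCCCCCCC(=O)O | starting material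
23 | (2E,6E)-3,7-dimethyl-9-[(1S)-2,6,6-trimethylcyclohex-2-en-1-yl]nona-2,6-dien-1-yl (9Z)-octadec-9-enoate | CCCCCCCC/C=C\CCCCCCCC(=O)OC/C=C(\C)CC/C=C(\C)CC[C@@H]1C(C)=CCCC1(C)C | target

**Step count and risks**

Total step count: 10. Longest linear sequence: 8 steps (steps 3–10, from but-3-yn-1-ol 8 through 17 and 20 to 23).

Steps most likely to fail:

1. Step 8. The telescoped sequence may break down at the coupling stage: the alkylpalladium formed from 17 carries allylic β-hydrogens and may lose one before transmetalation, residual Al–CH3 groups may transfer methyl in competition with the alkenyl group, and aluminium and zirconium residues may slow the zinc-to-palladium transfer. The fallback reverses the polarity of the two partners and uses the long-established alkenyl iodide/alkylzinc Negishi coupling. It sets out from 7: methylalumination as in step 8 gives 18, which is quenched with I2 in THF at −30 → 0 °C to give (6S)-6-[(3E)-4-iodo-3-methylbut-3-en-1-yl]-1,5,5-trimethylcyclohex-1-ene F1. Separately, bromide 17 is converted with activated Zn dust and LiCl in THF at 50 °C into the homoallylzinc bromide F2. Coupling of F1 with F2 under Pd(PPh3)4 in THF at rt to 50 °C should form the same C5–C6 bond and return to the route at 20. Oxidative addition then occurs at the alkenyl iodide, so the β-hydride problem of an alkyl electrophile does not arise.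

2. Step 4. Hydroxymethylation of the alanate may be inefficient, through slow depolymerisation of paraformaldehyde and competing protonolysis of the alkenyl–aluminium bond. The fallback replaces the one-carbon electrophile and the oxidation level: from 10, alkenylalane 12 is generated as in step 4 and treated directly with ethyl chloroformate (THF, 0 °C → rt) to give ethyl (2E)-5-[(4-methoxybenzyl)oxy]-3-methylpent-2-enoate F3. Reduction with i-Bu2AlH in CH2Cl2 at −78 °C returns to the route at 14.

3. Step 2. Enolisation may not be fully regioselective for the CH3 side, leading through the internal enol phosphate to allene or internal alkyne, and the elimination may stall at 5. The fallback builds the alkyne by one-carbon homologation instead. From 3, haloform cleavage (aq. NaOCl, NaOH, dioxane, 0 °C → rt) gives 3-[(1S)-2,6,6-trimethylcyclohex-2-en-1-yl]propanoic acid F4. LiAlH4 in Et2O gives 3-[(1S)-2,6,6-trimethylcyclohex-2-en-1-yl]propan-1-ol F5, and Dess–Martin periodinane (CH2Cl2, NaHCO3) gives 3-[(1S)-2,6,6-trimethylcyclohex-2-en-1-yl]propanal F6. Ohira–Bestmann homologation (dimethyl (1-diazo-2-oxopropyl)phosphonate, K2CO3, MeOH, rt) returns to the route at 7.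

**Further compounds**

F1 | step 8 | (6S)-6-[(3E)-4-iodo-3-methylbut-3-en-1-yl]-1,5,5-trimethylcyclohex-1-ene | I/C=C(\C)CC[C@@H]1C(C)=CCCC1(C)C
F2 | step 8 | bromo{(3E)-5-[(tert-butyldimethylsilyl)oxy]-3-methylpent-3-en-1-yl}zinc | Br[Zn]CC/C(C)=C/CO[Si](C)(C)C(C)(C)C
F3 | step 4 | ethyl (2E)-5-[(4-methoxybenzyl)oxy]-3-methylpent-2-enoate | CCOC(=O)/C=C(\C)CCOCc1ccc(OC)cc1
F4 | step 2 | 3-[(1S)-2,6,6-trimethylcyclohex-2-en-1-yl]propanoic acid | OC(=O)CC[C@@H]1C(C)=CCCC1(C)C
F5 | step 2 | 3-[(1S)-2,6,6-trimethylcyclohex-2-en-1-yl]propan-1-ol | OCCC[C@@H]1C(C)=CCCC1(C)C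
F6 | step 2 | 3-[(1S)-2,6,6-trimethylcyclohex-2-en-1-yl]propanal | O=CCC[C@@H]1C(C)=CCCC1(C)C
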